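Readings and results were computed with constants of no real substance; scatter was added.

| setting | grey | red | flask |
|---|---|---|---|
| starting material | 0.010 M (fed, over 1.0 min) | 0.015 M (fed, over 1.0 min) | 0.020 M (fed, over 1.0 min) |
| reagent in the second phase | 0.080 M | 0.080 M | 0.0800 M |
| protic impurity | 0.40 mM | 0.40 mM | 0.400 mM |
| remark | run made earlier; the fed solution adds 0.25 times the starting volume | run made earlier; the fed solution adds 0.25 times the starting volume | the fed solution adds 0.25 times the starting volume |
| time |  |  | 6.0 min |
| volume of the second phase over the first |  |  | 2.0 |

| run | time / min | starting material / % | target / % |
|---|---|---|---|
| grey | 0.500 | 47.7 | 2.1 |
| grey | 1.50 | 75.9 | 20.3 |
| grey | 3.00 | 46.9 | 33.4 |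
| grey | 4.00 | 33.8 | 35.6 |
| grey | 6.00 | 17.8 | 33.4 |
| red | 0.500 | 47.6 | 1.8 |
| red | 0.833 | 76.2 | 6.9 |
| red | 1.50 | 74.8 | 18.2 |
| red | 3.00 | 47.3 | 30.8 |
| red | 6.00 | 17.7 | 29.9 |

(each reading ± 0.5 percentage points)

- percentages count the starting material that a species holds: one side product counts as two
- every charge counts on the volume at the start, and the solution that is fed holds the whole dose
- in the second phase: reagent in the second phase; everything else is in the first
- charges count per volume of the first phase; a concentration in a rate is the amount of a species over the volume of its own phase; every rate counts per litre of the first phase
- steps thought possible: starting material + reagent in the reaction phase -> target; starting material + target -> side product; reagent in the reaction phase + target -> over-reacted product; target <-> isomer of the product; reagent in the reaction phase <-> reagent in the second phase; reagent in the reaction phase + protic impurity -> quenched reagent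
- the earlier runs hold the two phases in the same ratio of volumes as the flask asked about
- percentages count the whole charge, also what has not yet gone in
- the reaction counts as stopped when no species that holds the starting material changes by six tenths of a point or more over the second half of the time

- the state of affairs at 6.0 min: stopped, and by what, or still going (it is still moving / forward and back rates have come level / all of the starting material has reacted)
- conversion of starting material at 6.0 min
- amount of target at 6.0 min, in percent of the starting material charged
- amount of side product at 6.0 min, in percent of the starting material charged
- amount of isomer of the product at 6.0 min, in percent of the starting material charged

The leftover starting material at 6.00 min reads 17.8 % in the grey run and 17.7 % in the red run, though the red charge is 1.50 times the grey one. A leftover share that ignores the charge points to a decay of order one in starting material, with the reagent in the reaction phase held steady from the second phase: a pseudo-first-order decay. The objection is the larger flask, but its second phase still holds 4.00 equivalents of the charge. My estimate therefore keeps the grey leftover, which gives a conversion of 82.2 %, and the starting material of the grey and red runs is still falling at their last points, so my estimate for the flask is that it is still moving.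

Side product was not read, but it can be reckoned. Its step takes starting material and target together, so its share should grow with the charge, while the exits from target to isomer and over-reacted product should not. A straight line through the grey and red targets at 6.00 min reaches 40.4 % at zero charge, where side product vanishes. Divided by the conversion, that gives 49.1 %, the target share φ: target divided by the difference of conversion and side product. The same line puts the flask's target at 26.4 %, so side product is conversion minus target over φ, or 28.5 %. Two doubts remain. The line rests on two readings that scatter by 0.5 percentage points, and the side product reckoned from it may lean high: the side step also needs target, and the target readings fall as the charge rises.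

The forecast says it is still moving, with conversion 82 %, target 27 %, side product 16 % and isomer 20 %, the side product set “allowing for some curvature”. That side product is lower than my estimate.

The flask gives: it is still moving, conversion 81.9 %, target 27.8 %, side product 25.3 %, isomer 15.7 %.

    starting material + reagent in the reaction phase → target (k = 0.430 /M/s)
    starting material + target → side product (k = 0.230 /M/s)
    reagent in the reaction phase + target → over-reacted product (k = 0.160 /M/s)
    target ⇌ isomer of the product (K = 3.10, k = 0.00210 /s)
    reagent in the reaction phase ⇌ reagent in the second phase, rate k5*([reagent in the reaction phase] - [reagent in the second phase]/K5) per volume of the first phase (partition coefficient = 2.60, kL = 0.0430 /s)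
    reagent in the reaction phase + protic impurity → quenched reagent (k = 10.0 /M/s)

In the flask, conversion minus target over φ gives 25.3 %, against the computed 25.3 %. The conversion stands at 81.9 % on account of the reading time: the same flask read at 60.0 min instead gives >99.9 %. For the neighbour flask with 0.0080 M of starting material, the line gives target 34.8 %, and φ then gives side product 11.3 %. The computed neighbour holds target 34.1 % and side product 11.8 %.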